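**Retrosynthetic overview**
1. Feature: ring B (C5–C10) carries oxygen at C6, methyl groups at C8 and C10 and a carbon substituent (C11) at C9. This is the substitution pattern of 2,6-dimethyl-1,4-benzoquinone. The gem-dimethyl carbon C4 of ring A sits next to C5, where the disubstituted end of 4-methylpenta-1,3-diene would arrive. Numbering: decalin C1–C10; ring C = C8, C9, C11–C14 with spiro C13; ring E = C15–C20 with C17=O, C18–CH3 and C20–OH; ring D = O, C13, C15, C20, C19.
2. Ring D: O–C19 by intramolecular oxa-Michael addition of the C13 tertiary alcohol to a C17 enone. C13–C15 by aldol addition of an enantiopure ring-E dienolate to a C13 ketone that already bears the C6 acetate.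
3. Ring C: C11–C12 by aldol condensation of a C11 aldehyde with a C13 methyl ketone. C8–C14 and the C9=C11 methylene both come from one Claisen rearrangement of a C8=C9 allylic alcohol.
4. Ring A: C1–C10 and C4–C5 by a catalytic enantioselective quinone Diels–Alder reaction. C5 is epimerised afterwards through the C6 ketone, and C6, C8, C9 and C13 are relayed from C10.
5. Order of rings: B (from the quinone), A, C, E (attached as a unit), D.

Key step: step 1

Convention: Me-face = the face of the decalin that carries the C10 methyl group; H-face = the opposite face.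
Assumption: the (S)-prolinol-derived catalyst is written because the usual binding model (boron on O6, C5–H···O contact, one catalyst phenyl group covering the rear face) exposes the face that leads to (8aR)-3. The sense is to be confirmed on 3, and the mirror-image catalyst is equally available.

Step 1
Reactants: 1 2,6-dimethyl-1,4-benzoquinone; 2 4-methylpenta-1,3-diene
Product: 3 (4aS,8aR)-2,5,5,8a-tetramethyl-4a,5,8,8a-tetrahydronaphthalene-1,4-dione (cis-fused enedione; C5–H and C10–CH3 on the same face)
Conditions: (S)-3,3-diphenyl-1-(2-methylphenyl)tetrahydro-1H,3H-pyrrolo[1,2-c][1,3,2]oxazaborole (20 mol %), Tf2NH (18 mol %), CH2Cl2, −40 → −20 °C, 2 (5 equiv, slow addition)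
Reagents that add atoms: none
Why: The N-protonated oxazaborolidine binds O6 of 1, the carbonyl oxygen that is flanked by two C–H groups and made more basic by the two β-methyl groups, and so polarises the C5=C10 bond with C10 as the electrophilic end; the s-cis conformer of 2 then adds suprafacially in a concerted, strongly asynchronous [4+2] cycloaddition in which C1–C10 runs ahead of C4–C5. The closest known reactions are the oxazaborolidinium-catalysed Diels–Alder additions to methylated 1,4-benzoquinones and the Lewis-acid-directed additions of 1-substituted dienes to 1. Ring A closes in one [π4s+π2s] event from an open diene, and no second ring is formed. C10 is set by the catalyst, whose phenyl group covers one face of the bound C5=C10 bond, and C5 follows from suprafacial addition, hence the cis fusion; C1 and C4 each carry two identical substituents, so endo or exo approach creates no further centre. The step needs orientation, mono-addition and enantioface selectivity: the larger HOMO coefficient at the CH2 terminus of 2 matches C10 and the CMe2 terminus avoids the methyl-bearing carbon, the two quinone C=C bonds are symmetry-equivalent, and the remaining C7=C8 bond of 3 is a less activated and more hindered dienophile. The Z-methyl group of 2 raises the energy of the s-cis form, so excess diene, slow addition and a temperature above that usual for this catalyst are planned.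

Step 2
Reactants: 3 cis-fused enedione
Product: 5 cis-fused saturated 6,9-dione (C8 epimers), via ring-A alkene dione 4 (not isolated)
Conditions: H2 (3 atm), 10% Pd/C, EtOAc, rt
Reagents that add atoms: none
Why: Heterogeneous catalytic hydrogenation saturates first the electron-poor C7=C8 bond and then the cis-disubstituted C2=C3 bond while both ketones survive, and the new C8 centre is of no concern because it is α to C9=O and is equilibrated in step 3.

Step 3
Reactants: 5 cis-fused saturated 6,9-dione
Product: 6 trans-fused 4,4,8,10-tetramethyldecalin-6,9-dione (C5–H on the H-face; C8–CH3 equatorial)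
Conditions: NaOMe (0.3 equiv), MeOH, rt → 40 °C
Reagents that add atoms: none
Why: Base-catalysed epimerisation through the C5=C6 enolate is under thermodynamic control and should favour the trans-decalin, because in the cis isomer C4 is axial on ring B and pushes one of its methyl groups over C7 and C9, while the C8 methyl group settles in the equatorial position through the C8=C9 enolate.

Step 4
Reactants: 6 trans-fused 6,9-dione
Product: 7 6-hydroxy-9-ketone (C6–OH axial on the Me-face)
Conditions: NaBH4 (1.0 equiv), MeOH–CH2Cl2 (1:1), −40 °C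
Reagents that add atoms: none
Why: Chemoselective borohydride reduction takes the C6 ketone, whose neighbours are CH and CH2, in preference to the C9 ketone between quaternary C10 and methyl-bearing C8, and hydride arrives from the H-face because the axial methyl groups on C4 and C10 close the Me-face, which gives the axial alcohol as in the reduction of 6-oxo steroids and 6-oxodrimanes.

Step 5
Reactants: 7 6-hydroxy-9-ketone
Product: 8 6-benzyloxy-9-ketone
Conditions: 2-benzyloxy-1-methylpyridinium triflate (2 equiv), MgO, PhCF3, 85 °C
Reagents that add atoms: 2-benzyloxy-1-methylpyridinium triflate, C[n+]1ccccc1OCc1ccccc1.[O-]S(=O)(=O)C(F)(F)F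
Why: Benzyl transfer from the pyridinium salt proceeds under neutral conditions through a benzyl cation equivalent, so that the hindered axial alcohol is etherified without enolising the C9 ketone, and no stereocentre is touched.

Step 6
Reactants: 8 6-benzyloxy-9-ketone
Product: 10 C8=C9 enol triflate, via potassium enolate 9 (not isolated)
Conditions: KHMDS, THF, −78 → 0 °C; PhNTf2, 0 °C → rt
Reagents that add atoms: N-phenylbis(trifluoromethanesulfonimide), O=S(=O)(N(c1ccccc1)S(=O)(=O)C(F)(F)F)C(F)(F)F
Why: Because C10 is quaternary the C9 ketone can enolise only towards C8, so deprotonation followed by O-sulfonylation (enol triflate formation, well known for 2,2,6-trimethylcyclohexanone) gives a single regioisomer and erases the C8 centre.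

Step 7
Reactants: 10 C8=C9 enol triflate
Product: 11 methyl C8=C9-ene-11-oate (C11 = ester carbon on C9)
Conditions: Pd(OAc)2 (10 mol %), dppf (12 mol %), CO (1 atm), MeOH, Et3N, DMF, 65 °C
Reagents that add atoms: carbon monoxide, [C-]#[O+]; methanol, CO
Why: Palladium-catalysed methoxycarbonylation (oxidative addition of zerovalent palladium into the C9–O bond, CO insertion, methanolysis) brings in C11 without any nucleophilic attack on a hindered carbonyl group.

Step 8
Reactants: 11 methyl ester
Product: 12 C8=C9 allylic alcohol (C11H2OH on C9)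
Conditions: DIBAL-H (3 equiv), CH2Cl2, −78 → 0 °C; aq Rochelle salt
Reagents that add atoms: none
Why: DIBAL-H reduces the conjugated ester in a 1,2 sense to the primary allylic alcohol and leaves the tetrasubstituted alkene and the benzyl ether alone.

Step 9
Reactants: 12 allylic alcohol
Product: 14 C8-acetonyl C9-methylene decalin (C8–CH3 axial on the Me-face; C14 chain equatorial), via allyl isopropenyl ether 13 (not isolated)
Conditions: 2-methoxypropene (10 equiv), PPTS (5 mol %), toluene, sealed tube, 130 °C
Reagents that add atoms: 2-methoxypropene, COC(C)=C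
Why: Saucy–Marbet variant of the Claisen rearrangement: acid-catalysed exchange gives ether 13, whose [3,3] shift forms C8–C14 and moves the alkene to C9=C11 in one operation, the new bond arising on the H-face because the Me-face of C8 is syn-axial to the C10 methyl group, so that the C8 methyl ends up axial and the acetonyl chain equatorial, and the olefination of a C9 ketone between two quaternary carbons is avoided.

Step 10
Reactants: 14 C8-acetonyl C9-methylene decalin
Product: 16 C11/C13 diol (C9–H on the H-face; C13 carbinol epimers), via bis-boron adduct 15 (not isolated)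
Conditions: BH3·THF (4 equiv), THF, 0 → 40 °C; 3 M NaOH, 30% H2O2, 0 °C → rt
Reagents that add atoms: hydrogen peroxide, OO
Why: Hydroboration–oxidation places boron on the terminal C11 and delivers hydrogen to C9 from the H-face, since the axial methyl groups on C8 and C10 flank the Me-face, which sets C9–H anti to both methyl groups and C11 equatorial, while the ketone is reduced in passing to an epimer mixture that is erased in step 11.

Step 11
Reactants: 16 diol
Product: 17 C11 aldehyde C13 methyl ketone
Conditions: Dess–Martin periodinane (2.5 equiv), CH2Cl2, 0 °C → rt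
Reagents that add atoms: none
Why: Dess–Martin oxidation converts both alcohols under non-epimerising conditions, and the C9 formyl group is already in the more stable equatorial position.

Step 12
Reactants: 17 keto aldehyde
Product: 19 tricyclic C11=C12 en-13-one (B/C trans), via aldol 18 (not isolated)
Conditions: KOH, MeOH, rt → 50 °C
Reagents that add atoms: none
Why: Intramolecular aldol condensation: only attack of the C12 methyl-ketone enolate on the C11 aldehyde gives a six-membered ring (6-enolexo-exo-trig; all other enolate and carbonyl pairs would give four-membered rings), loss of water gives the enone, and the two equatorial bonds C8–C14 and C9–C11 make the B/C fusion trans.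

Step 13
Reactants: 19 tricyclic enone
Product: 21 tricyclic 6-hydroxy-13-ketone, via saturated benzyl ether 20 (not isolated)
Conditions: H2 (3 atm), Pd(OH)2/C, EtOH, rt
Reagents that add atoms: none
Why: Hydrogenation over Pd(OH)2/C saturates the disubstituted C11=C12 bond and then cleaves the benzyl ether by hydrogenolysis, no stereocentre being formed or touched.

Step 14
Reactants: 21 tricyclic 6-hydroxy-13-ketone
Product: 22 tricyclic 6-acetoxy-13-ketone
Conditions: Ac2O, Sc(OTf)3 (5 mol %), MeCN, 0 °C → rt
Reagents that add atoms: acetic anhydride, CC(=O)OC(C)=O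
Why: Sc(OTf)3-catalysed acylation generates a small, highly electrophilic acetylating species that reaches the axial C6 hydroxyl between the methyl groups on C4, C8 and C10, and the acetate is placed now, while this is the only hydroxyl group, because the later C20 hydroxyl would acylate faster.

Step 15
Reactants: 23 1,4-dioxaspiro[4.5]dec-6-en-8-one
Product: 24 7-iodo-1,4-dioxaspiro[4.5]dec-6-en-8-one
Conditions: I2, pyridine–CH2Cl2, 0 °C → rt
Reagents that add atoms: iodine, II
Why: α-Iodination of the enone by conjugate addition of pyridine, iodination of the enolate and elimination of pyridine is a standard reaction of cyclohexenones, and the ketal is inert to it.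

Step 16
Reactants: 24 iodo enone
Product: 25 (R)-7-iodo-1,4-dioxaspiro[4.5]dec-6-en-8-ol
Conditions: (S)-2-methyl-CBS-oxazaborolidine (10 mol %), BH3·SMe2, THF, −20 °C; MeOH
Reagents that add atoms: none
Why: Corey–Bakshi–Shibata reduction: the catalyst distinguishes the iodoalkenyl side (large) from the CH2 side (small) of the ketone and the (S)-catalyst delivers hydride to the face that gives the (R)-alcohol (future C17), 2-haloenones being among the best substrates for this reaction.

Step 17
Reactants: 25 (R)-iodo allylic alcohol
Product: 26 (R)-7-methyl-1,4-dioxaspiro[4.5]dec-6-en-8-ol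
Conditions: Me2Zn (3 equiv), Pd(dppf)Cl2 (5 mol %), THF, 50 °C
Reagents that add atoms: dimethylzinc, C[Zn]C
Why: Negishi coupling of the alkenyl iodide with Me2Zn (one equivalent is spent on the hydroxyl group) installs the C18 methyl group with retention of the ring alkene and does not touch C17.

Step 18
Reactants: 26 (R)-methyl allylic alcohol ketal
Product: 27 (R)-4-hydroxy-3-methylcyclohex-2-en-1-one
Conditions: PPTS (cat), acetone–H2O, rt
Reagents that add atoms: water, O
Why: Mild acid hydrolysis of the allylic ketal proceeds through a conjugated oxocarbenium ion and releases the enone, the C17 carbinol not being ionised under these conditions.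

Step 19
Reactants: 27 (R)-4-hydroxy-3-methylcyclohex-2-en-1-one
Product: 28 (R)-3-methyl-4-(triethylsilyloxy)cyclohex-2-en-1-one
Conditions: TESCl, imidazole, CH2Cl2, 0 °C
Reagents that add atoms: chlorotriethylsilane, CC[Si](Cl)(CC)CC
Why: Standard silylation, the triethylsilyl group being chosen because it can later be removed in the presence of a tert-butyldimethylsilyl ether.

Step 20
Reactants: 28 (R)-3-methyl-4-(triethylsilyloxy)cyclohex-2-en-1-one; 22 tricyclic 6-acetoxy-13-ketone
Product: 31 C13–C15 aldol adduct (C13–OH axial on the Me-face; C15 substituent trans to C17–OTES; C20 ketone), via lithium dienolate 29 (not isolated), via dichlorocerium dienolate 30 (not isolated)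
Conditions: 28 (2 equiv), LDA, THF, −78 °C; CeCl3 (anhydrous), −78 °C; 22, −78 °C; aq NH4Cl, −78 °C
Reagents that add atoms: none
Why: Kinetic α′-deprotonation and transmetalation give a weakly basic cerium dienolate, a class whose aldol addition to ketones suppresses enolisation and retro-aldol cleavage; it attacks the C13 ketone along the equatorial trajectory because the axial C8 methyl group blocks the axial one, which puts the C13 oxygen axial on the Me-face, and it reacts at C15 on the face opposite the C17 silyloxy group, held pseudoaxial by allylic strain with the C18 methyl group, the enantiopure dienolate being needed because C12 and C14 are both CH2 groups and ring C alone could not differentiate the two faces of ring E.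

Step 21
Reactants: 31 aldol adduct
Product: 32 C13/C20 diol (C20–OH cis to the C15 substituent)
Conditions: L-Selectride (2.5 equiv), THF, −78 °C; NaBO3·4H2O, THF–H2O, rt
Reagents that add atoms: none
Why: The bulky trialkylborohydride adds in a 1,2 sense because C18 is fully substituted and takes the equatorial trajectory, as in the reduction of 2-alkylcyclohexanones to cis-2-alkylcyclohexanols, which gives the pseudoaxial C20 alcohol cis to the equatorial C15 substituent, while the hindered C6 acetate survives at −78 °C.

Step 22
Reactants: 32 diol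
Product: 33 C20 tert-butyldimethylsilyl ether
Conditions: TBSOTf (1.2 equiv), 2,6-lutidine, CH2Cl2, −78 → −40 °C
Reagents that add atoms: tert-butyldimethylsilyl triflate, CC(C)(C)[Si](C)(C)OS(=O)(=O)C(F)(F)F
Why: A silyl triflate with a hindered base silylates the secondary allylic C20 hydroxyl much faster than the axial tertiary C13 hydroxyl, which masks C20–OH for the oxidation in step 24.

Step 23
Reactants: 33 C20 TBS, C17 TES bis-silyl ether
Product: 34 C17 allylic alcohol
Conditions: PPTS (0.2 equiv), MeOH–CH2Cl2, 0 °C
Reagents that add atoms: none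
Why: Mild acid-catalysed methanolysis cleaves a secondary triethylsilyl ether selectively in the presence of a tert-butyldimethylsilyl ether, an established difference in rate.

Step 24
Reactants: 34 C17 allylic alcohol
Product: 35 C17 enone (C18=C19) with C20–OTBS and free C13–OH
Conditions: Dess–Martin periodinane, CH2Cl2, 0 °C → rt
Reagents that add atoms: none
Why: Dess–Martin oxidation of the only oxidisable (secondary allylic) alcohol gives the C17 enone, the tertiary C13 alcohol being inert.

Step 25
Reactants: 35 C17 enone
Product: 37 CNP0188572.2 (target), via dihydroxy enone 36 (not isolated)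
Conditions: HF·pyridine, THF–pyridine, 0 °C → rt; after aq NaHCO3 wash, DBU (0.2 equiv), CH2Cl2, rt
Reagents that add atoms: none
Why: Fluoride-mediated desilylation frees C20–OH and base then triggers a 5-exo-trig intramolecular oxa-Michael addition of the C13 alcohol to C19, which can only occur on the ring-E face that carries C13 and therefore fixes C19, while reversible enolisation lets the C18 methyl group take the equatorial position cis to the ether oxygen.

**Compound list**
1 | 2,6-dimethyl-1,4-benzoquinone | CC1=CC(=O)C=C(C)C1=O | starting material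
2 | 4-methylpenta-1,3-diene | CC(C)=CC=C | starting material
3 | cis-fused Diels–Alder enedione | C[C@@]12CC=CC(C)(C)[C@@H]1C(=O)C=C(C)C2=O | intermediate
4 | ring-A alkene dione (C7–C8 saturated, not isolated) | C[C@@]12CC=CC(C)(C)[C@@H]1C(=O)CC(C)C2=O | intermediate
5 | cis-fused saturated 6,9-dione (C8 epimers) | C[C@@]12CCCC(C)(C)[C@@H]1C(=O)CC(C)C2=O | intermediate
6 | trans-fused 6,9-dione, C8–CH3 equatorial | O=C1C[C@H](C)C(=O)[C@]2(C)CCCC(C)(C)[C@@H]12 | intermediate
7 | 6-hydroxy-9-ketone, axial OH | O[C@H]1C[C@H](C)C(=O)[C@]2(C)CCCC(C)(C)[C@@H]12 | intermediate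
8 | 6-benzyloxy-9-ketone | c1ccccc1CO[C@H]1C[C@H](C)C(=O)[C@]2(C)CCCC(C)(C)[C@@H]12 | intermediate
9 | potassium C8=C9 enolate (not isolated) | c1ccccc1CO[C@H]1CC(C)=C([O-])[C@]2(C)CCCC(C)(C)[C@@H]12.[K+] | intermediate
10 | C8=C9 enol triflate | c1ccccc1CO[C@H]1CC(C)=C(OS(=O)(=O)C(F)(F)F)[C@]2(C)CCCC(C)(C)[C@@H]12 | intermediate
11 | methyl C8=C9-ene-11-oate | c1ccccc1CO[C@H]1CC(C)=C(C(=O)OC)[C@]2(C)CCCC(C)(C)[C@@H]12 | intermediate
12 | C8=C9 allylic alcohol | c1ccccc1CO[C@H]1CC(C)=C(CO)[C@]2(C)CCCC(C)(C)[C@@H]12 | intermediate
13 | allyl isopropenyl ether (not isolated) | c1ccccc1CO[C@H]1CC(C)=C(COC(C)=C)[C@]2(C)CCCC(C)(C)[C@@H]12 | intermediate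
14 | C8-acetonyl C9-methylene decalin | c1ccccc1CO[C@H]1C[C@](C)(CC(C)=O)C(=C)[C@]2(C)CCCC(C)(C)[C@@H]12 | intermediate
15 | bis-boron adduct (C11–BH2, C13–OBH2; not isolated) | c1ccccc1CO[C@H]1C[C@](C)(CC(C)OB)[C@@H](CB)[C@]2(C)CCCC(C)(C)[C@@H]12 | intermediate
16 | C11/C13 diol (C13 epimers) | c1ccccc1CO[C@H]1C[C@](C)(CC(C)O)[C@@H](CO)[C@]2(C)CCCC(C)(C)[C@@H]12 | intermediate
17 | C11 aldehyde C13 methyl ketone | c1ccccc1CO[C@H]1C[C@](C)(CC(C)=O)[C@@H](C=O)[C@]2(C)CCCC(C)(C)[C@@H]12 | intermediate
18 | tricyclic aldol (C11 carbinol, not isolated) | c1ccccc1CO[C@H]1C[C@]2(C)CC(=O)CC(O)[C@H]2[C@]2(C)CCCC(C)(C)[C@@H]12 | intermediate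
19 | tricyclic C11=C12 en-13-one | c1ccccc1CO[C@H]1C[C@]2(C)CC(=O)C=C[C@H]2[C@]2(C)CCCC(C)(C)[C@@H]12 | intermediate
20 | saturated benzyl ether (not isolated) | c1ccccc1CO[C@H]1C[C@]2(C)CC(=O)CC[C@H]2[C@]2(C)CCCC(C)(C)[C@@H]12 | intermediate
21 | tricyclic 6-hydroxy-13-ketone | O[C@H]1C[C@]2(C)CC(=O)CC[C@H]2[C@]2(C)CCCC(C)(C)[C@@H]12 | intermediate
22 | tricyclic 6-acetoxy-13-ketone | CC(=O)O[C@H]1C[C@]2(C)CC(=O)CC[C@H]2[C@]2(C)CCCC(C)(C)[C@@H]12 | intermediate
23 | 1,4-dioxaspiro[4.5]dec-6-en-8-one | O=C1C=CC2(CC1)OCCO2 | starting material
24 | 7-iodo-1,4-dioxaspiro[4.5]dec-6-en-8-one | O=C1C(I)=CC2(CC1)OCCO2 | intermediate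
25 | (R)-7-iodo-1,4-dioxaspiro[4.5]dec-6-en-8-ol | IC1=CC2(CC[C@H]1O)OCCO2 | intermediate
26 | (R)-7-methyl-1,4-dioxaspiro[4.5]dec-6-en-8-ol | CC1=CC2(CC[C@H]1O)OCCO2 | intermediate
27 | (R)-4-hydroxy-3-methylcyclohex-2-en-1-one | CC1=CC(=O)CC[C@H]1O | intermediate
28 | (R)-3-methyl-4-(triethylsilyloxy)cyclohex-2-en-1-one | CC1=CC(=O)CC[C@H]1O[Si](CC)(CC)CC | intermediate
29 | lithium cross-conjugated dienolate (not isolated) | CC1=CC(O[Li])=CC[C@H]1O[Si](CC)(CC)CC | intermediate
30 | dichlorocerium dienolate (not isolated) | CC1=CC(O[Ce](Cl)Cl)=CC[C@H]1O[Si](CC)(CC)CC | intermediate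
31 | C13–C15 aldol adduct | CC(=O)O[C@H]1C[C@]2(C)C[C@@](O)(CC[C@H]2[C@]2(C)CCCC(C)(C)[C@@H]12)[C@@H]1C[C@@H](O[Si](CC)(CC)CC)C(C)=CC1=O | intermediate
32 | C13/C20 diol | CC(=O)O[C@H]1C[C@]2(C)C[C@@](O)(CC[C@H]2[C@]2(C)CCCC(C)(C)[C@@H]12)[C@@H]1C[C@@H](O[Si](CC)(CC)CC)C(C)=C[C@@H]1O | intermediate
33 | C20 TBS ether | CC(=O)O[C@H]1C[C@]2(C)C[C@@](O)(CC[C@H]2[C@]2(C)CCCC(C)(C)[C@@H]12)[C@@H]1C[C@@H](O[Si](CC)(CC)CC)C(C)=C[C@@H]1O[Si](C)(C)C(C)(C)C | intermediate
34 | C17 allylic alcohol | CC(=O)O[C@H]1C[C@]2(C)C[C@@](O)(CC[C@H]2[C@]2(C)CCCC(C)(C)[C@@H]12)[C@@H]1C[C@@H](O)C(C)=C[C@@H]1O[Si](C)(C)C(C)(C)C | intermediate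
35 | C17 enone | CC(=O)O[C@H]1C[C@]2(C)C[C@@](O)(CC[C@H]2[C@]2(C)CCCC(C)(C)[C@@H]12)[C@@H]1CC(=O)C(C)=C[C@@H]1O[Si](C)(C)C(C)(C)C | intermediate
36 | dihydroxy enone (open form, not isolated) | CC(=O)O[C@H]1C[C@]2(C)C[C@@](O)(CC[C@H]2[C@]2(C)CCCC(C)(C)[C@@H]12)[C@@H]1CC(=O)C(C)=C[C@@H]1O | intermediate
37 | CNP0188572.2 | CC(=O)O[C@H]1C[C@]2(C)C[C@]3(CC[C@H]2[C@]2(C)CCCC(C)(C)[C@@H]12)O[C@@H]1[C@H](O)[C@H]3CC(=O)[C@@H]1C | target

Total steps: 25. Longest linear sequence: 20 steps (1–14, then 20–25). The ring-E branch (15–19) has 5 steps.

**Steps most likely to fail**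

1. Step 1.
- Risk: acid-induced oligomerisation of 2 may outrun a cycloaddition that is slowed by the Z-methyl group. Raising the temperature may also erode the facial selectivity.
- Fallback (from 1, back at 5): the diene is made more nucleophilic instead of forcing the conditions.
- Mesityl oxide is converted (LDA, THF, −78 °C; TBSOTf) into 2-(tert-butyldimethylsilyloxy)-4-methylpenta-1,3-diene F1. It belongs to the 2-silyloxydiene class that is the standard partner of this catalyst.
- Both donor groups direct its CH2 terminus to C10, so the same two bonds form under the same catalyst and give the C2-silyloxy cis adduct F2.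
- Hydrogenation of the enedione bond (H2, Pd/C) gives the dihydro silyl enol ether F3, and dilute HCl in THF gives the cis-fused 2,6,9-trione F4.
- Ethane-1,2-dithiol with BF3·OEt2 converts the only ketone that lies between two CH2 groups into the C2 dithiolane F5. Raney nickel then removes it to give 5.

2. Step 20.
- Risk: proton transfer from the ketone to the dienolate, and retro-aldol cleavage of the congested tertiary aldolate before the quench, may keep conversion low.

3. Step 21.
- Risk: hydride may be delivered along the axial trajectory and give the wrong configuration at C20. The lithium alkoxide may also undergo retro-aldol cleavage.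
- Fallback (from 31, back at 32): the sterically easy reduction is accepted and C20 is inverted afterwards.
- Luche reduction (NaBH4, CeCl3·7H2O, MeOH, −78 °C), which is non-basic, gives the equatorial C20 epimer of the diol F6.
- Mitsunobu reaction (4-nitrobenzoic acid, PPh3, DIAD, THF) inverts C20 and gives the C20 4-nitrobenzoate F7.
- Brief K2CO3/MeOH cleaves this activated ester, but not the hindered C6 acetate, to give 32.

**Further compounds**
F1 | step 1 | 2-(tert-butyldimethylsilyloxy)-4-methylpenta-1,3-diene | C=C(O[Si](C)(C)C(C)(C)C)C=C(C)C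
F2 | step 1 | C2-silyloxy cis adduct | C[C@@]12CC(O[Si](C)(C)C(C)(C)C)=CC(C)(C)[C@@H]1C(=O)C=C(C)C2=O
F3 | step 1 | dihydro silyl enol ether | C[C@@]12CC(O[Si](C)(C)C(C)(C)C)=CC(C)(C)[C@@H]1C(=O)CC(C)C2=O
F4 | step 1 | cis-fused 2,6,9-trione | C[C@@]12CC(=O)CC(C)(C)[C@@H]1C(=O)CC(C)C2=O
F5 | step 1 | C2 dithiolane | C[C@@]12CC3(SCCS3)CC(C)(C)[C@@H]1C(=O)CC(C)C2=O
F6 | step 21 | C20 epimer of the diol | CC(=O)O[C@H]1C[C@]2(C)C[C@@](O)(CC[C@H]2[C@]2(C)CCCC(C)(C)[C@@H]12)[C@@H]1C[C@@H](O[Si](CC)(CC)CC)C(C)=C[C@H]1O
F7 | step 21 | C20 4-nitrobenzoate | CC(=O)O[C@H]1C[C@]2(C)C[C@@](O)(CC[C@H]2[C@]2(C)CCCC(C)(C)[C@@H]12)[C@@H]1C[C@@H](O[Si](CC)(CC)CC)C(C)=C[C@@H]1OC(=O)c1ccc(cc1)[N+](=O)[O-]
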